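Numbers refer to the compound list after the steps. Phenalenone locants (C1–C9b) are used for the arene throughout.

## Analysis of the target

- Spiropreussione B is an octacyclic spiro-bisnaphthalene built on a 9-hydroxyphenalen-1-one: ring A is the enone ring C1–C3, ring B the benzene ring C3a–C6a, ring C the ring carrying the chelated 9-OH.
- Ring B is fused at C5–C6 to a five-membered carbocycle (ring D). Ring D shares one bond with a 4-hydroxycyclopent-2-enone (ring E) and carries, on the carbon bound to C6, the spiro ketal carbon of a naphtho[1,8-de][1,3]dioxine (ring F on a naphthalene).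
- There are two stereocentres and they are adjacent: the ring-fusion CH (S), flanked by the enone carbonyl and the ketal carbon, and the tertiary carbinol carbon on C5 (R). Rings D and E form a diquinane, so H and OH are necessarily cis and only the absolute sense has to be chosen.
- Sensitive groups:
  - the tertiary β-hydroxy ketone (retro-aldol, dehydration);
  - the ketone whose β-carbon bears two aryloxy groups (β-elimination of naphthoxide once the α-CH is enolised);
  - the γ-hydroxy enone;
  - the 9-hydroxyphenalenone, an acidic, chelating vinylogous acid whose O-alkyl derivatives are vinylogous esters open to nucleophiles.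
- The difficulty sits on the hindered C5/C6 edge of ring B (C6 is peri to C7–H): a quaternary aryl ketal next to a tertiary benzylic alcohol, with no other stereogenic element from which chirality could be relayed.
- The strategy rests on the bond between the carbinol carbon and the ring-fusion CH. It is the one bond common to rings D and E, and its ends are the two ends of a β-hydroxy ketone.
- Opening that bond as a retro-aldol, after saturating the C=C of ring E, unfolds both five-membered rings into one achiral eight-membered ring fused to ring B. This is a cyclooctane-1,4-dione: the aryl ketone on C5 and the dialkyl ketone are separated by CH2–CH2, and the ketal carbon sits next to the only CH2 that can close back.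
- A 5-substituted 9-hydroxyphenalenone is symmetric through C5 because of fast O–H tautomerism, so C4 and C6 are equivalent. This removes one regiochemical question from the arene synthesis.

## Retrosynthetic reasoning

**21 to 20.** The ring-E double bond is removed first. Ketol 20 has a single CH2–CH2 edge next to its ketone; the other α-carbon, the ring-fusion CH, has no β-hydrogen. The forward dehydrogenation can therefore only give 21 and touches neither stereocentre. Only one step then follows the stereo-defining event.

**20 to 19.** The bond between the carbinol carbon and the ring-fusion CH is cut as an aldol. No other bond opens rings D and E together, and no other cut leaves an achiral precursor. Dione 19 has no stereocentre, because the two ketal oxygens belong to one symmetric diol. The forward transannular aldol has to form one C–C bond, two rings and both stereocentres under the control of a chiral secondary-amine catalyst. Regiochemistry is not in question: every other enol or enamine of 19 could only close a three-membered ring.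

**19 to 16.** The eight-membered ring is opened at C2–C3, the only ring bond flanked on both sides by carbons that can carry oxygen. Oxidation levels are adjusted so that the ring is closed on alcohols, not on two electron-poor enones. Dione 19 comes from saturated diol 18, 18 from the Z-cyclooctene diol 17, and 17 by ring-closing metathesis of the bis-allylic diol 16. The carbinol configurations of 16–18 are irrelevant because all are erased on oxidation to 19.

**16 to 9.** Both allylic alcohols come from aldehydes and vinylmagnesium bromide 10.
- The ketal-side aldehyde 15 is cut at its two ketal C–O bonds. Both oxygens sit on a carbon β to the aldehyde, so they come from double conjugate addition of 1,8-dihydroxynaphthalene 14 to ynal 13. This fixes which carbon becomes the ketal and needs no ketalisation of a hindered aryl ketone.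
- During that base-mediated step the aryl side must carry neither a carbonyl nor a free hydroxyl. An ortho carbonyl would be attacked by the intermediate enolate, closing ring D prematurely and without stereocontrol. A free benzylic hydroxyl would add to the ynal.
- The aryl-side vinyl carbinol is therefore installed first (11, from aldehyde 9 and 10) and carried as its acetate (12, then 13 after unmasking the ynal). The second addition of 10 removes the acetate in the same operation.

**9 to 7.** The aryl–alkyne bond is cut (Sonogashira) to bromo aldehyde 7 and the propynal acetal 8. In 7 the bromide is ortho to a formyl group and conjugated to the phenalenone carbonyl, so it is activated for oxidative addition.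

**7 to 1 and 2.** The ortho bromo/formyl pattern is the signature of a Vilsmeier-type bromoformylation of a cyclic aryl ketone, here perinaphthanone 4. Its carbonyl carbon becomes C6 and its α-CH2 becomes C5, so no regiochemical choice arises.
- Ring B is placed last on a 1,8-dioxygenated naphthalene. The two oxygens of 4 are already peri to each other, as O1 and O9 of the phenalenone must be.
- Phenalene 5 then needs only loss of hydride and of two O-methyl groups to become 7.
- Ketone 4 is cut at its aryl–acyl and aryl–alkyl bonds to 1,8-dimethoxynaphthalene 1 and 3-chloropropanoyl chloride 2, through chloroketone 3. Both new bonds form para to a methoxy group.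
- Ring construction on a preformed 9-hydroxyphenalenone was not pursued, because electrophilic substitution there has no reliable preference for C5/C6.

## Alternatives that were turned down

**Alternative 1:** benzannulation that builds ring B last.
- Disconnection: the key-step product A1 is taken apart at C3a–C4 and C5–C6.
- Forward key step: a quinone carbonyl peri to an aryl alkyne closes onto the triple bond under a carbophilic gold catalyst to give a benzopyrylium ion. This ion undergoes [4+2] addition with an ethynyl group held on the carbinol carbon. Collapse of the adduct gives benzene ring B and, because the dienophile is tethered, the five-membered ketone ring.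
- For: it is more convergent than the chosen route, forms the crowded C5/C6 edge and a ring in one operation, and places both stereocentres on a small cyclopentenone where asymmetric methods are mature. On convergence it is stronger.
- Against: A1 still lacks the spiro ketal. Its C6 acyl group is half of a β-diketone, flanked by C7–H and the enolisable ring-fusion CH. It would have to be ketalised with 14 selectively, beside two other carbonyls and under acid, in the presence of a tertiary silyl ether prone to elimination and retro-aldol. The hardest bond of the molecule is left to the end, followed by desilylation and O-demethylation.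
- Comparison: the chosen route makes the ketal early by conjugate addition, where the position is fixed by the ynal, and has one step after the key step.

**Alternative 2:** cationic spirocyclisation that forms the aryl–ketal bond.
- Disconnection: the key-step product A2 is cut between C6 and the spiro carbon.
- Forward key step: an α-oxo ketene acetal of the naphthodioxine is protonated at carbon to a dioxinylium ion. The adjacent α-carbon of the naphthalene attacks it, closing ring D and creating the quaternary centre. The ring-fusion CH is set by that protonation, cis to the existing carbinol.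
- For: the quaternary ketal carbon is made through a strongly stabilised cation, with no oxygen nucleophile adding to a hindered centre. On this bond it is probably stronger than the double conjugate addition of step 8.
- Against: the carbinol must already be present, enantioenriched, as a tertiary, benzylic and allylic alcohol, and must survive the Brønsted acid that generates the cation. The phenalenone has to travel masked (dihydro, dioxolane, methyl ether) to keep the arene nucleophilic, so three unmasking steps follow on the complete acid- and oxidant-sensitive ketol.
- Comparison: the chosen route creates both stereocentres from an achiral compound in the last C–C bond-forming step and carries the free 9-hydroxyphenalenone throughout.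

**Alternative 3:** double oxa-Michael and aldol cascade.
- Disconnection: both ketal C–O bonds and the ring-fusion C–C bond of A3 are cut at once.
- Forward key step: diol 14 adds twice to the β-carbon of an ynone. The enolate released by the second addition is trapped by the neighbouring aryl ketone, closing the dioxine and ring D. Ring E would follow by aldol condensation of the acetyl group with the unmasked aldehyde.
- For: this is the shortest plan. It needs no medium ring and no metathesis, it uses the same ketal-forming reaction as step 8, and it forms the same C–C bond as the chosen key step as an unstrained five-ring closure. On step economy it is clearly stronger.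
- Against: the two stereocentres arise in a base-mediated, reversible cascade. The nucleophile is generated by an achiral addition, so there is no handle for absolute control. The cis relationship of the acetyl and dimethoxymethyl groups in A3, needed for ring E, is not enforced in an open-chain aldol.
- Comparison: the chosen route spends steps on an eight-membered ring. In return it gets a known catalytic, enantioselective closure in which the cis fusion is intrinsic. This cascade is also the side reaction that the acetate in steps 6–9 is there to prevent.

Key step: step 13

## Remarks on the chemistry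

- 9-Hydroxyphenalen-1-ones are drawn in the O–H tautomer of the target SMILES; the two chelate tautomers interconvert rapidly and are one compound.
- 1,8-Dimethoxynaphthalene 1 is taken as a catalogue compound.
- Compounds 11–13 and 15 are racemates and 16–18 are mixtures of racemic diastereomers; these carbinol centres are erased in step 12.

## Route

Step 1
Reactants: 1 1,8-dimethoxynaphthalene; 2 3-chloropropanoyl chloride
Product: 4 6,7-dimethoxy-2,3-dihydro-1H-phenalen-1-one, via chloroketone 3 (not isolated)
Conditions: AlCl3, CH2Cl2, 0 °C; then P2O5–MeSO3H (Eaton's reagent), 60 °C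
Reagents that add atoms: none
Why: Friedel–Crafts acylation goes para to a methoxy group at the α-position C4; in strong acid the β-chloro ketone loses HCl and the protonated aryl vinyl ketone alkylates the peri carbon C5, which is para to the second methoxy group (peri-annulation). The symmetry of 1 makes the outcome unambiguous.

Step 2
Reactants: 4 6,7-dimethoxy-2,3-dihydro-1H-phenalen-1-one
Product: 5 3-bromo-6,7-dimethoxy-1H-phenalene-2-carbaldehyde
Conditions: PBr3, DMF, CHCl3, 0 → 60 °C; aq. NaOAc
Reagents that add atoms: N,N-dimethylformamide CN(C)C=O; phosphorus tribromide BrP(Br)Br; water O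
Why: Vilsmeier–Haack–Arnold bromoformylation, as with 1-tetralones: the bromo-iminium salt formylates the only enolisable α-CH2 and turns the carbonyl carbon into the vinyl bromide. The ring positions ortho to the methoxy groups are far less reactive than the enol.

Step 3
Reactants: 5 3-bromo-6,7-dimethoxy-1H-phenalene-2-carbaldehyde
Product: 7 6-bromo-9-hydroxy-1-oxo-1H-phenalene-5-carbaldehyde, via dimethoxyphenalenium salt 6 (not isolated)
Conditions: DDQ, CH2Cl2, 0 °C; then BBr3, −78 → 0 °C; H2O
Reagents that add atoms: none
Why: DDQ abstracts hydride from the doubly benzylic CH2 of the 1H-phenalene (which becomes C4–H), giving the 1,9-dimethoxyphenalenium ion, a doubly O-methylated 9-oxidophenalenone. BBr3 then cleaves both methyl groups, the first as easily as from an oxonium salt and the second with chelation by the peri carbonyl. Any CH2 tautomer of 5 gives the same cation, and either order of demethylation ends in the same chelated 9-hydroxyphenalenone.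

Step 4
Reactants: 7 6-bromo-9-hydroxy-1-oxo-1H-phenalene-5-carbaldehyde; 8 3,3-diethoxyprop-1-yne
Product: 9 6-(3,3-diethoxyprop-1-yn-1-yl)-9-hydroxy-1-oxo-1H-phenalene-5-carbaldehyde
Conditions: PdCl2(PPh3)2 (5 mol %), CuI (10 mol %), Et3N, DMF, 50 °C
Reagents that add atoms: none
Why: Sonogashira coupling. The C–Br bond is activated by the ortho formyl group and by conjugation with the phenalenone carbonyl; the tertiary amine cannot add to the phenalenone, and the chelated 9-OH is carried as its ammonium salt.

Step 5
Reactants: 9 6-(3,3-diethoxyprop-1-yn-1-yl)-9-hydroxy-1-oxo-1H-phenalene-5-carbaldehyde; 10 vinylmagnesium bromide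
Product: 11 6-(3,3-diethoxyprop-1-yn-1-yl)-9-hydroxy-5-(1-hydroxyprop-2-en-1-yl)-1H-phenalen-1-one (racemic)
Conditions: THF, −78 °C (2.5 equiv of 10); aq. NH4Cl
Reagents that add atoms: none
Why: Grignard 1,2-addition to the non-enolisable aryl aldehyde. The first equivalent converts the 9-hydroxyphenalenone into its magnesium chelate, a delocalised vinylogous carboxylate that is inert to further addition; the new carbinol centre is racemic and is erased in step 12.

Step 6
Reactants: 11 6-(3,3-diethoxyprop-1-yn-1-yl)-9-hydroxy-5-(1-hydroxyprop-2-en-1-yl)-1H-phenalen-1-one
Product: 12 1-[6-(3,3-diethoxyprop-1-yn-1-yl)-9-hydroxy-1-oxo-1H-phenalen-5-yl]prop-2-en-1-yl acetate (racemic)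
Conditions: Ac2O (1.2 equiv), pyridine, DMAP (cat.), CH2Cl2, 0 °C; aq. NaHCO3
Reagents that add atoms: acetic anhydride CC(=O)OC(C)=O
Why: DMAP-catalysed acetylation of the only nucleophilic hydroxyl; an O-acetate of the chelated vinylogous acid would be a mixed anhydride and does not survive bicarbonate work-up. The ester keeps the benzylic oxygen from adding to the ynal of step 7 (5-exo-dig oxa-Michael) and keeps the aryl side non-electrophilic during ketal formation.

Step 7
Reactants: 12 1-[6-(3,3-diethoxyprop-1-yn-1-yl)-9-hydroxy-1-oxo-1H-phenalen-5-yl]prop-2-en-1-yl acetate
Product: 13 1-[9-hydroxy-1-oxo-6-(3-oxoprop-1-yn-1-yl)-1H-phenalen-5-yl]prop-2-en-1-yl acetate (racemic)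
Conditions: CF3CO2H, H2O, CH2Cl2, 0 °C → rt
Reagents that add atoms: water O
Why: Acid hydrolysis of the propargylic diethyl acetal to the ynal. The allylic, benzylic acetate sits on an electron-poor arene and should not ionise under these conditions.

Step 8
Reactants: 13 1-[9-hydroxy-1-oxo-6-(3-oxoprop-1-yn-1-yl)-1H-phenalen-5-yl]prop-2-en-1-yl acetate; 14 1,8-dihydroxynaphthalene
Product: 15 1-{9-hydroxy-1-oxo-6-[2-(2-oxoethyl)naphtho[1,8-de][1,3]dioxin-2-yl]-1H-phenalen-5-yl}prop-2-en-1-yl acetate (racemic)
Conditions: i-Pr2NEt (3 equiv), DABCO (20 mol %), MeCN, 0 °C → rt; pH 5 buffer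
Reagents that add atoms: none
Why: Double oxa-Michael addition of a bis-phenol to an activated alkyne, the known route from catechols and ynones to cyclic aryl ketals. The naphthoxide adds to the β-carbon of the ynal and the second peri hydroxyl closes the six-membered 1,3-dioxine onto the resulting β-aryloxy enal, so both oxygens end on the carbon bound to C6. With the aryl side masked as an acetate, the intermediate enolate has no ortho carbonyl to attack.

Step 9
Reactants: 15 1-{9-hydroxy-1-oxo-6-[2-(2-oxoethyl)naphtho[1,8-de][1,3]dioxin-2-yl]-1H-phenalen-5-yl}prop-2-en-1-yl acetate; 10 vinylmagnesium bromide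
Product: 16 9-hydroxy-6-[2-(2-hydroxybut-3-en-1-yl)naphtho[1,8-de][1,3]dioxin-2-yl]-5-(1-hydroxyprop-2-en-1-yl)-1H-phenalen-1-one (diastereomer mixture)
Conditions: CeCl3, THF, −78 → 0 °C (5 equiv of 10); aq. NH4Cl
Reagents that add atoms: none
Why: Organocerium 1,2-addition to the enolisable β-ketal aldehyde, which avoids deprotonation and hence β-elimination of naphthoxide. On warming, excess vinylmagnesium bromide cleaves the acetate, so the second allylic alcohol is unmasked in the same flask; both carbinol centres are unselective and are erased in step 12.

Step 10
Reactants: 16 bis-allylic diol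
Product: 17 Z-cyclooctene diol: 9-hydroxyphenalen-1-one with C5 and C6 bridged by C5–CH(OH)–CH=CH–CH(OH)–CH2–C(spiro), the spiro carbon being C2 of the naphtho[1,8-de][1,3]dioxine (diastereomer mixture)
Conditions: second-generation Grubbs catalyst (10 mol %), 1,4-benzoquinone (20 mol %), CH2Cl2 (2 mM), 40 °C
Reagents that add atoms: none
Why: Ring-closing metathesis of two monosubstituted allylic-alcohol olefins. Closure of the eight-membered ring is helped by the ortho-fused arene and the quaternary spiro carbon, which hold the vinyl groups close; only the Z-cyclooctene can form. Benzoquinone suppresses ruthenium hydride isomerisation of the allylic alcohols.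

Step 11
Reactants: 17 Z-cyclooctene diol
Product: 18 saturated diol: 9-hydroxyphenalen-1-one with C5 and C6 bridged by C5–CH(OH)–CH2–CH2–CH(OH)–CH2–C(spiro) (diastereomer mixture)
Conditions: 2-nitrobenzenesulfonyl hydrazide, Et3N, CH2Cl2, rt
Reagents that add atoms: none
Why: Diimide, released from the sulfonyl hydrazide, reduces the strained, unpolarised cis ring alkene by concerted syn hydrogen transfer. The conjugated C2=C3 bond of the phenalenone is not attacked and no benzylic C–O hydrogenolysis can occur, which is why catalytic hydrogenation is avoided.

Step 12
Reactants: 18 saturated diol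
Product: 19 benzo-fused cyclooctane-1,4-dione spiroketal: 9-hydroxyphenalen-1-one with C5 and C6 bridged by C5–C(=O)–CH2–CH2–C(=O)–CH2–C(spiro), the spiro carbon being C2 of the naphtho[1,8-de][1,3]dioxine (achiral)
Conditions: Dess–Martin periodinane (2.5 equiv), CH2Cl2, 0 °C → rt
Reagents that add atoms: none
Why: Dess–Martin oxidation of both secondary alcohols under near-neutral, non-enolising conditions. The γ-hydroxy ketone formed first equilibrates with its transannular lactol but is drained through the open form; all diastereomers converge on one achiral dione.

Step 13
Reactants: 19 benzo-fused cyclooctane-1,4-dione spiroketal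
Product: 20 cis-fused ketol (saturated analogue of the target): ring-fusion CH (S) bound to the spiro carbon, the cyclopentanone carbonyl and the carbinol carbon; carbinol carbon (R) on C5
Conditions: (2S,4R)-4-fluoroproline (20 mol %), DMSO, rt
Reagents that add atoms: none
Why: The catalyst condenses with the unconjugated dialkyl ketone and the iminium ion equilibrates to both enamines. Only the enamine towards the CH2 next to the ketal carbon can reach the aryl ketone, since any other enol or enamine carbon would close a three-membered ring, so the unproductive enamine simply reverts (Curtin–Hammett). C–C bond formation across the ring, assisted by the carboxylic acid hydrogen bond to the aryl ketone oxygen, gives the iminium ion of the ketol, and hydrolysis frees the catalyst; this is the known proline-type transannular aldol of cyclooctane-1,4-diones to bicyclo[3.3.0]octane ketols. The cyclopentanone ring closes 5-(enolendo)-exo-trig, a mode disfavoured in open chains but imposed here by the medium ring that holds donor and acceptor within bonding distance; the indane ring D closes 5-(enolexo)-exo-trig. The cis fusion, with H and OH on the same face, is the only one a diquinane formed this way can adopt, so the relative configuration is intrinsic. Dione 19 is achiral, so the absolute configuration of both centres comes from the catalyst alone, which selects one of the two enantiomeric ring conformers in the hydrogen-bonded transition state; the sense on this benzo-fused substrate must be confirmed on the first run, and the (2R,4S) catalyst is used if it is opposite. The step needs three selectivities: no amine attack on the phenalenone (the free chelated 9-OH makes it a vinylogous acid, not a vinylogous ester), no lasting loss of naphthoxide from the enamine β-position (the leaving oxygen stays tethered and re-adds), and no racemic background closure (neutral DMSO, room temperature).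

Step 14
Reactants: 20 cis-fused ketol
Product: 21 spiropreussione B
Conditions: 2-iodoxybenzoic acid (IBX), 4-methoxypyridine N-oxide, DMSO, rt → 40 °C
Reagents that add atoms: none
Why: IBX dehydrogenation of a ketone to the enone (enolisation, single-electron oxidation, loss of the β-hydrogen). The ring-fusion α-carbon has no β-hydrogen, so only the CH2–CH2 edge can be desaturated; the N-oxide ligand allows reaction near room temperature, which protects the tertiary aldol from retro-aldol cleavage, and neither stereocentre is touched.

## Compound list

1 | 1,8-dimethoxynaphthalene | COc1cccc2cccc(OC)c12 | starting material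
2 | 3-chloropropanoyl chloride | O=C(Cl)CCCl | starting material
3 | 3-chloro-1-(4,5-dimethoxynaphthalen-1-yl)propan-1-one | O=C(CCCl)c1ccc(OC)c2c(OC)cccc12 | intermediate
4 | 6,7-dimethoxy-2,3-dihydro-1H-phenalen-1-one | O=C1CCc2ccc(OC)c3c(OC)ccc1c23 | intermediate
5 | 3-bromo-6,7-dimethoxy-1H-phenalene-2-carbaldehyde | O=CC1=C(Br)c2ccc(OC)c3c(OC)ccc(C1)c23 | intermediate
6 | 6-bromo-5-formyl-1,9-dimethoxyphenalenium 2,3-dichloro-5,6-dicyano-4-hydroxyphenolate | C[O+]=C1C=Cc2cc(C=O)c(Br)c3ccc(OC)c1c23.[O-]c1c(Cl)c(Cl)c(O)c(C#N)c1C#N | intermediate
7 | 6-bromo-9-hydroxy-1-oxo-1H-phenalene-5-carbaldehyde | O=C1C=Cc2cc(C=O)c(Br)c3ccc(O)c1c23 | intermediate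
8 | 3,3-diethoxyprop-1-yne | C#CC(OCC)OCC | starting material
9 | 6-(3,3-diethoxyprop-1-yn-1-yl)-9-hydroxy-1-oxo-1H-phenalene-5-carbaldehyde | O=C1C=Cc2cc(C=O)c(C#CC(OCC)OCC)c3ccc(O)c1c23 | intermediate
10 | vinylmagnesium bromide | C=C[Mg]Br | starting material
11 | 6-(3,3-diethoxyprop-1-yn-1-yl)-9-hydroxy-5-(1-hydroxyprop-2-en-1-yl)-1H-phenalen-1-one (racemic) | O=C1C=Cc2cc(C(O)C=C)c(C#CC(OCC)OCC)c3ccc(O)c1c23 | intermediate
12 | 1-[6-(3,3-diethoxyprop-1-yn-1-yl)-9-hydroxy-1-oxo-1H-phenalen-5-yl]prop-2-en-1-yl acetate (racemic) | O=C1C=Cc2cc(C(OC(C)=O)C=C)c(C#CC(OCC)OCC)c3ccc(O)c1c23 | intermediate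
13 | 1-[9-hydroxy-1-oxo-6-(3-oxoprop-1-yn-1-yl)-1H-phenalen-5-yl]prop-2-en-1-yl acetate (racemic) | O=C1C=Cc2cc(C(OC(C)=O)C=C)c(C#CC=O)c3ccc(O)c1c23 | intermediate
14 | 1,8-dihydroxynaphthalene | Oc1cccc2cccc(O)c12 | starting material
15 | 1-{9-hydroxy-1-oxo-6-[2-(2-oxoethyl)naphtho[1,8-de][1,3]dioxin-2-yl]-1H-phenalen-5-yl}prop-2-en-1-yl acetate (racemic) | O=C1C=Cc2cc(C(OC(C)=O)C=C)c(C3(CC=O)Oc4cccc5cccc(c45)O3)c3ccc(O)c1c23 | intermediate
16 | 9-hydroxy-6-[2-(2-hydroxybut-3-en-1-yl)naphtho[1,8-de][1,3]dioxin-2-yl]-5-(1-hydroxyprop-2-en-1-yl)-1H-phenalen-1-one (diastereomer mixture) | O=C1C=Cc2cc(C(O)C=C)c(C3(CC(O)C=C)Oc4cccc5cccc(c45)O3)c3ccc(O)c1c23 | intermediate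
17 | Z-cyclooctene diol, C5–CH(OH)–CH=CH–CH(OH)–CH2–C(spiro)–C6 bridge on the 9-hydroxyphenalenone (diastereomer mixture) | O=C1C=Cc2cc3c(c4ccc(O)c1c24)C1(Oc2cccc4cccc(c24)O1)CC(O)/C=C\C3O | intermediate
18 | saturated diol, C5–CH(OH)–CH2–CH2–CH(OH)–CH2–C(spiro)–C6 bridge (diastereomer mixture) | O=C1C=Cc2cc3c(c4ccc(O)c1c24)C1(Oc2cccc4cccc(c24)O1)CC(O)CCC3O | intermediate
19 | benzo-fused cyclooctane-1,4-dione spiroketal, C5–C(=O)–CH2–CH2–C(=O)–CH2–C(spiro)–C6 bridge (achiral) | O=C1C=Cc2cc3c(c4ccc(O)c1c24)C1(Oc2cccc4cccc(c24)O1)CC(=O)CCC3=O | intermediate
20 | cis-fused ketol, ring-fusion CH (S), carbinol carbon (R) | O=C1C=Cc2cc3c(c4ccc(O)c1c24)C1(Oc2cccc4cccc(c24)O1)[C@@H]1C(=O)CC[C@]31O | intermediate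
21 | spiropreussione B | O=C1C=Cc2cc3c(c4ccc(O)c1c24)C1(Oc2cccc4cccc(c24)O1)[C@@H]1C(=O)C=C[C@]31O | target

## Step count and least certain steps

Total step count: 14. Longest linear sequence: 14 steps (from 1; compounds 2, 8, 10 and 14 are bought).

**Step 13 (key step).**
- Risk: low or wrong enantiofacial selectivity, or stalled conversion. The productive enamine must form at a CH2 next to a quaternary ketal carbon, the aryl ketone on C5 is hindered, and reversible β-elimination of naphthoxide or a slow retro-aldol/aldol equilibration could erode enantiopurity.
- Fallback (from 19, back at 20): the ring is closed without chiral induction using pyrrolidinium acetate in DMSO. The racemic ketol is resolved by preparative chromatography on a chiral stationary phase. The wanted antipode is 20; the mirror-image ketol F1 is returned to the racemate by retro-aldol/aldol equilibration under the same achiral amine salt and resolved again.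

**Step 8.**
- Risk: the second C–O bond may not close. The quaternary ketal carbon forms next to a peri-hindered, ortho-substituted arene, and under base the ketal is in equilibrium with the ring-opened β-aryloxy enal. C-alkylation of the naphthoxide and acetyl transfer are lesser risks.
- Fallback (from 13 and 14, back at 15): the reaction is stopped after the first addition (one equivalent of amine, −20 °C) at the β-(8-hydroxy-1-naphthyloxy) enal F2. The dioxine is then closed under Brønsted acid (camphorsulfonic acid, CH2Cl2). There the carbonyl-protonated vinylogous ester is attacked by the free naphthol, and neither an enolate nor β-elimination of an aryloxide can intervene.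

**Step 10.**
- Risk: oligomerisation in place of ring closure, because the eight-membered ring is strained and one diastereomer of 16 may place its vinyl groups badly; also ruthenium hydride isomerisation of the allylic alcohols to ethyl ketones.
- Fallback (from 9, back at 17): the ring is closed by an intramolecular Nozaki–Hiyama–Kishi addition.
  - Aldehyde 9 and ethynylmagnesium bromide give the propargylic alcohol F3, which is acetylated to the propargylic acetate F4.
  - Acetal hydrolysis as in step 7 gives the ynal F5, and addition of 14 as in step 8 gives the spiroketal aldehyde F6.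
  - Iodination of the terminal alkyne (N-iodosuccinimide, AgNO3 cat.) gives the iodoalkyne F7, and diimide reduction gives the (Z)-iodoalkene F8.
  - CrCl2 with catalytic NiCl2 in DMSO at high dilution adds the alkenylchromium to the aldehyde, forming the C3–C4 bond and the Z-cyclooctene irreversibly as the ring-closed monoacetate F9.
  - Methanolysis (K2CO3, MeOH) returns 17.

**Step 3.**
- Risk: the cationic intermediate may be intercepted at ring carbons (C6–Br is a vinylogous acyl bromide position), or demethylation may be incomplete, leaving regioisomeric methyl ethers.
- Fallback (from 5, back at 7): the order is inverted. BBr3 first cleaves both ethers of the neutral phenalene to the dihydroxyphenalene F10, handled under argon. DDQ or air then dehydrogenates this electron-rich bis-naphthol directly to 7, so no alkoxyphenalenium ion is formed.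

**Step 14.**
- Risk: retro-aldol or dehydration of the tertiary β-hydroxy ketone on warming, or oxidation of the electron-rich naphthodioxine by IBX.
- Fallback (from 20, back at 21): Saegusa–Ito oxidation.
  - TMSOTf and Et3N (CH2Cl2, −78 → 0 °C) silylate both hydroxyls and enolise the ketone away from the ring fusion, giving the tris(trimethylsilyl) enol ether F11.
  - Pd(OAc)2 in MeCN gives the bis(trimethylsilyl) enone F12.
  - Dilute HCl in MeOH removes the silyl groups to give 21.

## Further compounds

F1 | step 13 | mirror-image ketol (enantiomer of 20) | O=C1C=Cc2cc3c(c4ccc(O)c1c24)C1(Oc2cccc4cccc(c24)O1)[C@H]1C(=O)CC[C@@]31O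
F2 | step 8 | 1-{9-hydroxy-6-[1-(8-hydroxynaphthalen-1-yl)oxy-3-oxoprop-1-en-1-yl]-1-oxo-1H-phenalen-5-yl}prop-2-en-1-yl acetate (racemic, alkene geometry open) | O=C1C=Cc2cc(C(OC(C)=O)C=C)c(C(=CC=O)Oc3cccc4cccc(O)c34)c3ccc(O)c1c23
F3 | step 10 | 6-(3,3-diethoxyprop-1-yn-1-yl)-9-hydroxy-5-(1-hydroxyprop-2-yn-1-yl)-1H-phenalen-1-one (racemic) | O=C1C=Cc2cc(C(O)C#C)c(C#CC(OCC)OCC)c3ccc(O)c1c23
F4 | step 10 | 1-[6-(3,3-diethoxyprop-1-yn-1-yl)-9-hydroxy-1-oxo-1H-phenalen-5-yl]prop-2-yn-1-yl acetate (racemic) | O=C1C=Cc2cc(C(OC(C)=O)C#C)c(C#CC(OCC)OCC)c3ccc(O)c1c23
F5 | step 10 | 1-[9-hydroxy-1-oxo-6-(3-oxoprop-1-yn-1-yl)-1H-phenalen-5-yl]prop-2-yn-1-yl acetate (racemic) | O=C1C=Cc2cc(C(OC(C)=O)C#C)c(C#CC=O)c3ccc(O)c1c23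
F6 | step 10 | 1-{9-hydroxy-1-oxo-6-[2-(2-oxoethyl)naphtho[1,8-de][1,3]dioxin-2-yl]-1H-phenalen-5-yl}prop-2-yn-1-yl acetate (racemic) | O=C1C=Cc2cc(C(OC(C)=O)C#C)c(C3(CC=O)Oc4cccc5cccc(c45)O3)c3ccc(O)c1c23
F7 | step 10 | 1-{9-hydroxy-1-oxo-6-[2-(2-oxoethyl)naphtho[1,8-de][1,3]dioxin-2-yl]-1H-phenalen-5-yl}-3-iodoprop-2-yn-1-yl acetate (racemic) | O=C1C=Cc2cc(C(OC(C)=O)C#CI)c(C3(CC=O)Oc4cccc5cccc(c45)O3)c3ccc(O)c1c23
F8 | step 10 | (Z)-1-{9-hydroxy-1-oxo-6-[2-(2-oxoethyl)naphtho[1,8-de][1,3]dioxin-2-yl]-1H-phenalen-5-yl}-3-iodoprop-2-en-1-yl acetate (racemic) | O=C1C=Cc2cc(C(OC(C)=O)/C=C\I)c(C3(CC=O)Oc4cccc5cccc(c45)O3)c3ccc(O)c1c23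
F9 | step 10 | Z-cyclooctene diol 17 as the monoacetate of the hydroxyl on the carbon bound to C5 (diastereomer mixture) | O=C1C=Cc2cc3c(c4ccc(O)c1c24)C1(Oc2cccc4cccc(c24)O1)CC(O)/C=C\C3OC(C)=O
F10 | step 3 | 3-bromo-6,7-dihydroxy-1H-phenalene-2-carbaldehyde | O=CC1=C(Br)c2ccc(O)c3c(O)ccc(C1)c23
F11 | step 14 | tris(trimethylsilyl) derivative of 20 (silyl enol ether towards the CH2, silylated carbinol and 9-hydroxyl) | O=C1C=Cc2cc3c(c4ccc(O[Si](C)(C)C)c1c24)C1(Oc2cccc4cccc(c24)O1)[C@@H]1C(O[Si](C)(C)C)=CC[C@]31O[Si](C)(C)C
F12 | step 14 | bis(trimethylsilyl) ether of spiropreussione B | O=C1C=Cc2cc3c(c4ccc(O[Si](C)(C)C)c1c24)C1(Oc2cccc4cccc(c24)O1)[C@@H]1C(=O)C=C[C@]31O[Si](C)(C)C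
A1 | alternative 1 | methoxyphenalenone-fused indanedione triethylsilyl ether | O=C1C=Cc2cc3c(c4ccc(OC)c1c24)C(=O)[C@@H]1C(=O)C=C[C@]31O[Si](CC)(CC)CC
A2 | alternative 2 | masked spiropreussione B (dihydrophenalenone dioxolane, methyl ether) | C12(OCCO2)CCc2cc3c(c4ccc(OC)c1c24)C1(Oc2cccc4cccc(c24)O1)[C@@H]1C(=O)C=C[C@]31O
A3 | alternative 3 | spiroketal aldol adduct with cis acetyl and dimethoxymethyl groups | O=C1C=Cc2cc3c(c4ccc(O)c1c24)C1(Oc2cccc4cccc(c24)O1)[C@H](C(C)=O)[C@]3(O)C(OC)OC
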